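The vessel was a closed, stirred flask at constant temperature, and I charged it identically for each run and changed the temperature.

    substrate + free catalyst → free catalyst + intermediate (k1 = 1300 L mol⁻¹ s⁻¹, Ea1 = 39.0 kJ mol⁻¹)
    partner + second catalyst + intermediate → second catalyst + product (k2 = 54000 L² mol⁻² s⁻¹, Ea2 = 27.0 kJ mol⁻¹)
    second catalyst + impurity → spent catalyst (k3 = 1.3 × 10⁶ L mol⁻¹ s⁻¹, Ea3 = 28.0 kJ mol⁻¹)
    substrate + product ⇌ idle adduct, settled at all times (K4 = 95 L mol⁻¹, ΔH4 = −31.0 kJ mol⁻¹)
    (constants at 25 °C)

| flask | substrate | partner | free catalyst | second catalyst | impurity | temperature | time |
|---|---|---|---|---|---|---|---|
| Sunday's | 13 mM | 16.9 mM | 65 µM | 65 µM | 31 µM | 25 °C | 1.0 min |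
| Friday's | 13 mM | 16.9 mM | 65 µM | 65 µM | 31 µM | 40 °C | 1.0 min |
| Wednesday's | 13 mM | 16.9 mM | 65 µM | 65 µM | 31 µM | 10 °C | 1.0 min |

1. the flask that comes out highest in amount of product, in percent of the substrate charged, or "all alike" when all lie within 1.5 percentage points (Sunday's / Friday's / Wednesday's / all alike)
2. product at the end, in percent of the substrate charged, Sunday's
3. product at the end, in percent of the substrate charged, Friday's
4. product at the end, in percent of the substrate charged, Wednesday's

- a species is counted by the substrate in it: one idle adduct counts as two
- amounts and yields of product count idle adduct too
- the list of constants is for 25 °C, to be carried to other temperatures by the activation energies and enthalpies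
- in an amount of product, one idle adduct counts as one product

I reckoned with two times. Free catalyst survives step 1, so substrate had a half-life of 8.20 s in Sunday's flask. Impurity meets second catalyst on a scale of 0.0118 s, far shorter than that half-life, so I took 34.0 µM of second catalyst as surviving from the start. Step 2 returns what survives, so with partner at its charge I got 22.3 s in Sunday's flask. This is the clearance half-life: the time in which step 2 halves intermediate at the surviving second catalyst and the charged partner. Since substrate's half-life was shorter than the clearance half-life by a factor of 2.72, I expected intermediate to pile up in Sunday's flask, with step 2 as the rate-limiting step for the later part of the run.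

I solved both ends and joined them. Early on in Sunday's flask, substrate needs about its mean life, 11.8 s, to become intermediate. Later, intermediate and partner fall together by a second-order law, with substrate the limiting reagent. Starting that law late by the mean life, and setting idle adduct aside, I got 64.1 % for Sunday's. Carrying the constants to each temperature gave 80.1 % for Friday's and 37.9 % for Wednesday's.

The forecast named Friday's as highest, with 61 % for Sunday's, 79 % for Friday's and 37 % for Wednesday's, on the ground that “the partner-dependent second step is the bottleneck and the yield climbs strongly with temperature”. My figures lay above its figures for each flask.

The simulation put Friday's highest, with 61.7 % for Sunday's, 79.5 % for Friday's and 36.3 % for Wednesday's.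

In Sunday's flask at 0.134 min, intermediate's half-life by step 2 stood at 0.39 min against my 0.372 min and substrate's 0.14 min by step 1, and at the end 36.1 % of the charged substrate stood as intermediate and 1.29 % as substrate. With 0.053 mM of impurity in the neighbour of Sunday's flask, the clearance half-life came to 1.05 min, the joined law gave 35.9 %, and that flask ended at 35.3 % product with 63.4 % as intermediate.

The constants come from no measurement; what happens was integrated by code.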